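## Structural features

- The target is an achiral 2,2-dimethyl-2H-chromene. Benzene ring A is fused through C4a and C8a to pyran ring B (O1, quaternary C2 with two methyl groups, styrenic C3=C4).
- Ring A is a fully differentiated resorcinol. The oxygen on C7 is a 3-methylbut-2-enyl (prenyl) ether and the oxygen on C8a is the ring B oxygen. C4a carries C4 of ring B, C5 carries a two-carbon tether to the para-hydroxyphenyl ring C, and C6 and C8 carry hydrogen.
- There is no stereocentre, so no stereocentres stand next to each other. The C3=C4 bond is fixed cis by the ring and the prenyl alkene is trisubstituted.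
- The fragile groups are the aryl prenyl ether (acid, zerovalent palladium, heat), the chromene double bond (acid, oxidants, hydrogenation) and the free phenol of ring C.
- The real difficulty is regiochemical. Three phenolic oxygens must be told apart, and ring B must be fused at C4a, between O-bearing C8a and the arm-bearing C5, not at the more nucleophilic C8 between the two oxygens.
- The key step exploits the contiguous array C7(O)–C8(H)–C8a(O)–C4a(C)–C5(C)–C6(H) of ring A. A vinylketene supplies C7, C4a, C5 and C6 and an ynol silyl ether supplies C8 and C8a. C7 emerges as a free hydroxyl, C8a as a silyl ether, and the prenyl group and the arm are already in place on C4a and C5.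

## Logic of the disconnections

**20 to 19.** The O1–C2 bond is cut, and the C3=C4 bond is traced back to the double bond of a C-prenyl group. An ortho-prenylphenol is the simplest open form of a 2,2-dimethylchromene, so all of ring B disappears. The forward step must close 6-endo, must choose the C-prenyl alkene over the O-prenyl alkene, and must leave the ring C phenol alone.

**19 to 18.** The two O–Si bonds (on C8a–O and on the ring C oxygen) are cut. Both hydroxyls that must be free before ring closure carry the same fluoride-labile group, so one operation unmasks them. The demand is a fluoride source mild enough for the allyl aryl ether.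

**18 to 16 and 17.** The bond between the C7 oxygen and the prenyl CH2 is cut. In 16 the C7 hydroxyl is the only free one, so the etherification needs no selectivity among oxygens. It must favour O- over C-alkylation and leave the silyl ethers in place.

**16 to 10 and 11 (key).** C7–C8, C8a–C4a and C6–C7 are cut, which opens ring A. Four adjacent substituents with both oxygens differentiated then come from two acyclic pieces, and the ring and its regiochemistry are gained in one step. The atom mapping was checked: the ketene carbon becomes C7, the ketene α-carbon C4a, the vinyl carbons C5 and C6, and the alkyne carbons C8 and C8a. The forward step requires that the Wolff rearrangement outruns hydrogen migration and that the ketene meets 11 before it meets 16.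

**10 to 8.** The C=N2 bond at the future C4a is cut. The diazo carbon is the only enolisable α-position on that side of the ketone, so diazo transfer is regiochemically unambiguous. The methylene enone is base-sensitive, which demands an activation method that tolerates it.

**8 to 3 and 6.** The bond between the carbonyl carbon (future C7) and the vinylic carbon (future C5) is cut. This gives an acyl donor 6 and a 1,1-disubstituted vinyl anion 7, which 3 delivers directly. Both halves are one or two steps from catalogue compounds. Compared with a route through a benzylic Grignard reagent and a dihalopropene, this saves about two steps and avoids a labile para-silyloxybenzyl halide. The demand is regioselective vinyl anion formation and single acylation.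

**6 to 4.** The amide C–N bond is cut; the acid carries the prenyl unit and the future C4a.

**3 to 2 to 1.** The C=N bond and then the O–Si bond are cut. 1 already contains ring C, the two-carbon tether and the carbon that becomes C5.

## Other disconnections considered

**Alternative 1:** The cuts are C5–CH2 of the arm and C4a–C4, both made on a purchased resorcinol.

- Forward step: 1-iodo-2,4-bis(methoxymethoxy)benzene A1, [4-(2-bromoethyl)phenoxy]triisopropylsilane A2 and 2-methylbut-3-en-2-ol A3 would be joined in one Catellani reaction (palladium catalyst, a strained bicyclic olefin as transient mediator, carbonate base). Ortho-alkylation at the free position next to iodine and Heck termination at the ipso carbon would give the allylic alcohol A4.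
- Acid would then remove both acetals and close ring B by ionisation of the tertiary allylic alcohol, giving 2,2-dimethyl-5-{2-[4-(triisopropylsilyloxy)phenyl]ethyl}-2H-chromen-7-ol A5. Prenylation of its single free hydroxyl and desilylation would finish.
- In favour: ring A is bought, two C–C bonds form in one step under positional control by the iodine and its ortho substituent, and no diazo compound or photoreactor is needed. About six steps would suffice, which is better than the chosen plan. The differentiation of the ring A oxygens (ring closure before alkylation) is equal in quality to that of the chosen plan.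
- Against: A2 is a 2-arylethyl bromide that eliminates readily to a styrene under hot basic conditions, and its oxidative addition to the palladacycle must beat both this and the direct Heck coupling of A1. The E double bond of A4 cannot close directly, so ring closure needs acid on an electron-rich resorcinol, where cationic oligomerisation and loss of the silyl ether are conceivable.
- Comparison: the chosen plan derives the substitution pattern from a pericyclic cascade with no acid and no transition metal before the last step. Alternative 1 is shorter but rests on a three-component coupling whose weakest partner is the one needed here.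

**Alternative 2:** Ring B is cut at C8a–O1, C4a–C4 and O1–C2, and the C5–CH2 bond is left for a late cross-coupling.

- Forward step: fluoride would release from 3-chloro-5-(3-methylbut-2-enyloxy)-2-(trimethylsilyl)phenyl trifluoromethanesulfonate A6 an aryne spanning C8a and C4a. 3-Methylbut-2-enal A7 adds its carbonyl group across it, with oxygen going to C8a, remote from chlorine. The benzoxete opens to an ortho-quinone methide, and oxa-6π electrocyclisation gives 5-chloro-2,2-dimethyl-7-(3-methylbut-2-enyloxy)-2H-chromene A8.
- A palladium-catalysed sp2–sp3 coupling would then replace chlorine by the 2-arylethyl group.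
- In favour: ring B and the prenyl ether are set without any oxidation step, which is better than the chosen plan's oxidative ring closure. The arm enters last, which is better than the chosen plan for varying ring C.
- Against: A6 needs four or five steps of its own. Arynes undergo ene reactions with trisubstituted alkenes bearing allylic hydrogens, and both the prenyl ether and A7 offer such alkenes. The last coupling must activate a hindered, electron-rich aryl chloride peri to C4, with an alkyl metal bearing β-hydrogens, in the presence of an aryl prenyl ether that zerovalent palladium can ionise.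
- Comparison: the step count is about equal. The chosen plan sets all four ring A substituents in the ring-forming event, whereas alternative 2 leaves the hardest bond to the end.

**Alternative 3:** Ring A is cut at C4a–C5 and C8–C8a and is built at the cyclohexanedione oxidation level.

- Forward step: (E)-6-[4-(benzyloxy)phenyl]hex-3-en-2-one A9 and dimethyl malonate A10 would combine under methoxide by Michael addition and Claisen closure to the dioxo ester A11. Dehydrogenation would give methyl 2-{2-[4-(benzyloxy)phenyl]ethyl}-4,6-dihydroxybenzoate A12, whose ester carbon sits on C4a and becomes C4.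
- In favour: the reagents are cheap, the chemistry is ionic and easy to scale, and there is no diazo compound; on robustness at scale it is better than the chosen plan. In A12 the hydroxyl next to the ester is hydrogen-bonded, so the C7 hydroxyl can be prenylated selectively, a differentiation equal to that of the chosen plan.
- Against: the ring needs a separate aromatisation. The ester must be converted into C4, C3 and C2 (reduction, addition of a 2-methylpropenyl metal, dehydrative closure). The benzyl ether cannot be removed by hydrogenolysis once the alkenes are present, so a protecting-group exchange is needed.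
- Comparison: ten to twelve steps would be needed, more than the chosen plan, and ring B is assembled from small pieces instead of one prenyl group.

Key step: step 6

Assumption: (triisopropylsilyloxy)ethyne, a distillable ynol silyl ether, is taken as a stock reagent and enters as a starting material.

## Route

Step 1
Reactants: 1 raspberry ketone (4-(4-hydroxyphenyl)butan-2-one)
Product: 2 silyl ether 4-[4-(triisopropylsilyloxy)phenyl]butan-2-one
Conditions: i-Pr3SiCl (1.2 equiv), imidazole (2.5 equiv), DMF, 23 °C
Reagents that add atoms: chlorotriisopropylsilane, CC(C)[Si](Cl)(C(C)C)C(C)C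
Why: Imidazole-promoted O-silylation of a phenol; the ketone is inert, and the bulky aryl silyl ether withstands the organolithium and amide bases of steps 4 and 5.

Step 2
Reactants: 2 silyl ether 4-[4-(triisopropylsilyloxy)phenyl]butan-2-one
Product: 3 (E)-2,4,6-triisopropyl-N'-{4-[4-(triisopropylsilyloxy)phenyl]butan-2-ylidene}benzenesulfonohydrazide
Conditions: 2,4,6-(i-Pr)3C6H2SO2NHNH2 (1.05 equiv), MeCN, 23 °C
Reagents that add atoms: 2,4,6-triisopropylbenzenesulfonohydrazide, NNS(=O)(=O)c1c(C(C)C)cc(C(C)C)cc1C(C)C
Why: Condensation of a ketone with an arenesulfonohydrazide; the hydrazone should form mainly as the E isomer, with the sulfonamide nitrogen syn to the methyl group, and no acid is added so the aryl silyl ether is safe.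

Step 3
Reactants: 4 5-methylhex-4-enoic acid
Product: 6 N-methoxy-N,5-dimethylhex-4-enamide, via acyl imidazolide 5 (not isolated)
Conditions: 1,1'-carbonyldiimidazole (1.1 equiv), CH2Cl2, 23 °C; then MeNHOMe·HCl (1.2 equiv), 23 °C
Reagents that add atoms: N,O-dimethylhydroxylamine hydrochloride, CNOC.Cl; 1,1'-carbonyldiimidazole, O=C(n1ccnc1)n1ccnc1 (imidazolyl group only in 5)
Why: Activation of the acid as its acyl imidazolide and aminolysis (Weinreb amide synthesis); the neutral conditions spare the trisubstituted alkene, which an acid chloride route could hydrochlorinate.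

Step 4
Reactants: 3 (E)-2,4,6-triisopropyl-N'-{4-[4-(triisopropylsilyloxy)phenyl]butan-2-ylidene}benzenesulfonohydrazide; 6 N-methoxy-N,5-dimethylhex-4-enamide
Product: 8 enone 7-methyl-2-{2-[4-(triisopropylsilyloxy)phenyl]ethyl}octa-1,6-dien-3-one, via vinyllithium 7 (not isolated)
Conditions: 3 (1.2 equiv), n-BuLi (2.4 equiv), THF, −78 °C then 0 °C; 6 (1.0 equiv), −78 to 0 °C; inverse quench into cold 1 M HCl
Reagents that add atoms: n-butyllithium, [Li]CCCC (lithium only in 7)
Why: Shapiro reaction: n-BuLi removes N–H and then a methyl hydrogen syn to the sulfonamide, and loss of sulfinate and N2 at 0 °C gives the 1,1-disubstituted vinyllithium 7, which the Weinreb amide 6 acylates only once. The inverse acidic quench protonates the released amine before it can add to the methylene enone.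

Step 5
Reactants: 8 enone 7-methyl-2-{2-[4-(triisopropylsilyloxy)phenyl]ethyl}octa-1,6-dien-3-one
Product: 10 diazo ketone 4-diazo-7-methyl-2-{2-[4-(triisopropylsilyloxy)phenyl]ethyl}octa-1,6-dien-3-one, via trifluoroacetyl diketone 9 (not isolated)
Conditions: LiN(SiMe3)2 (1.1 equiv), THF, −78 °C; CF3CO2CH2CF3 (1.2 equiv), −78 °C; cold 5% HCl wash, solvent exchange (9 not purified); 4-AcNHC6H4SO2N3 (1.5 equiv), Et3N (1.5 equiv), H2O (1 equiv), MeCN, 23 °C
Reagents that add atoms: 2,2,2-trifluoroethyl trifluoroacetate, O=C(OCC(F)(F)F)C(F)(F)F (trifluoroacetyl group only in 9); 4-acetamidobenzenesulfonyl azide, CC(=O)Nc1ccc(cc1)S(=O)(=O)N=[N+]=[N-]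
Why: Detrifluoroacetylative diazo transfer, a method suited to base-sensitive enones: the hindered silylamide enolises only the saturated α-CH2, Claisen acylation gives 9, and the sulfonyl azide transfers N2 while the trifluoroacetyl group leaves as the N-sulfonyl amide. The acetamido-substituted azide is chosen as the less shock-sensitive transfer reagent.

Step 6
Reactants: 10 diazo ketone 4-diazo-7-methyl-2-{2-[4-(triisopropylsilyloxy)phenyl]ethyl}octa-1,6-dien-3-one; 11 (triisopropylsilyloxy)ethyne
Product: 16 phenol 4-(3-methylbut-2-enyl)-3-(triisopropylsilyloxy)-5-{2-[4-(triisopropylsilyloxy)phenyl]ethyl}phenol, via vinylketene 12 (not isolated), via vinylcyclobutenone 13 (not isolated), via dienylketene 14 (not isolated), via cyclohexadienone 15 (not isolated)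
Conditions: 11 (1.5 equiv), degassed ClCH2CH2Cl (0.05–0.1 M), hν (medium-pressure Hg lamp, Pyrex filter), 23 °C; then 80 °C
Reagents that add atoms: none
Why: Photochemical Wolff rearrangement of 10 expels N2 and shifts the alkenyl group to the diazo carbon, giving vinylketene 12 with the prenyl group on the ketene α-carbon. Alkyne 11 adds in a polarised [2+2] step in which its unsubstituted carbon attacks the ketene carbonyl carbon (C7–C8) and its silyloxy-bearing carbon closes onto the α-carbon (C8a–C4a), giving the 3-silyloxy-4-vinylcyclobutenone 13. 4π electrocyclic opening of 13 gives dienylketene 14, 6π electrocyclisation (C6–C7) gives cyclohexadienone 15, and tautomerisation gives phenol 16; the closest known reaction type is the photochemical α-diazo ketone form of the Danheiser benzannulation with siloxyalkynes, which gives resorcinol monosilyl ethers. Ring A thus closes by a thermal disrotatory 6π electrocyclisation of the isomer of 14 that has the vinyl group cis to the ketene arm, while the other isomer can return to 13 by reversible closure. No stereocentre remains, because the quaternary carbon of racemic 13 becomes sp2. The selectivity needed is regiochemical and is secured by the polarity of 11 (nucleophilic at CH, electrophilic at C–O after attack) matched to the ketene, so the silyl ether lands on C8a beside the prenyl group and the free hydroxyl on C7. Dilution and an excess of 11 keep the ketene from acylating 16, and the final heating should drive any remaining 13 to 16.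

Step 7
Reactants: 16 phenol 4-(3-methylbut-2-enyl)-3-(triisopropylsilyloxy)-5-{2-[4-(triisopropylsilyloxy)phenyl]ethyl}phenol; 17 prenyl bromide (1-bromo-3-methylbut-2-ene)
Product: 18 ether 2-(3-methylbut-2-enyl)-5-(3-methylbut-2-enyloxy)-1-(triisopropylsilyloxy)-3-{2-[4-(triisopropylsilyloxy)phenyl]ethyl}benzene
Conditions: 17 (1.3 equiv), K2CO3 (2 equiv), acetone, 23–40 °C
Reagents that add atoms: none
Why: Williamson etherification of the only free phenol; the polar aprotic medium favours O- over C-alkylation, and the aryl triisopropylsilyl ethers should withstand anhydrous K2CO3.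

Step 8
Reactants: 18 ether 2-(3-methylbut-2-enyl)-5-(3-methylbut-2-enyloxy)-1-(triisopropylsilyloxy)-3-{2-[4-(triisopropylsilyloxy)phenyl]ethyl}benzene
Product: 19 diphenol 3-[2-(4-hydroxyphenyl)ethyl]-2-(3-methylbut-2-enyl)-5-(3-methylbut-2-enyloxy)phenol
Conditions: n-Bu4NF (2.5 equiv), AcOH (2.5 equiv), THF, 0 °C
Reagents that add atoms: none
Why: Fluoride-mediated cleavage of both aryl silyl ethers, driven by Si–F bond formation; acetic acid buffers the phenoxides so the allyl aryl ether and the electron-rich diphenol are not exposed to strong base.

Step 9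
Reactants: 19 diphenol 3-[2-(4-hydroxyphenyl)ethyl]-2-(3-methylbut-2-enyl)-5-(3-methylbut-2-enyloxy)phenol
Product: 20 target 4-{2-[2,2-dimethyl-7-(3-methylbut-2-enyloxy)-2H-chromen-5-yl]ethyl}phenol
Conditions: PdCl2(MeCN)2 (10 mol %), 1,4-benzoquinone (1.5 equiv), 1,4-dioxane, 23–40 °C
Reagents that add atoms: none
Why: Wacker-type oxidative cyclisation of an ortho-prenylphenol: divalent palladium activates the C-prenyl alkene, the C8a hydroxyl attacks its more substituted carbon (6-endo), and β-hydride elimination toward C4 gives the 2H-chromene, since C2 has no hydrogen. Benzoquinone reoxidises zerovalent palladium; the O-prenyl alkene has no internal nucleophile and the ring C hydroxyl is out of reach, so only ring B should close.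

## Compound list

1 | 4-(4-hydroxyphenyl)butan-2-one (raspberry ketone) | CC(=O)CCc1ccc(O)cc1 | starting material
2 | 4-[4-(triisopropylsilyloxy)phenyl]butan-2-one | CC(=O)CCc1ccc(O[Si](C(C)C)(C(C)C)C(C)C)cc1 | intermediate
3 | (E)-2,4,6-triisopropyl-N'-{4-[4-(triisopropylsilyloxy)phenyl]butan-2-ylidene}benzenesulfonohydrazide | C/C(CCc1ccc(O[Si](C(C)C)(C(C)C)C(C)C)cc1)=N\NS(=O)(=O)c1c(C(C)C)cc(C(C)C)cc1C(C)C | intermediate
4 | 5-methylhex-4-enoic acid | CC(C)=CCCC(=O)O | starting material
5 | 1-(1H-imidazol-1-yl)-5-methylhex-4-en-1-one | CC(C)=CCCC(=O)n1ccnc1 | intermediate (not isolated)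
6 | N-methoxy-N,5-dimethylhex-4-enamide | CC(C)=CCCC(=O)N(C)OC | intermediate
7 | {4-[4-(triisopropylsilyloxy)phenyl]but-1-en-2-yl}lithium | [Li]C(=C)CCc1ccc(O[Si](C(C)C)(C(C)C)C(C)C)cc1 | intermediate (not isolated)
8 | 7-methyl-2-{2-[4-(triisopropylsilyloxy)phenyl]ethyl}octa-1,6-dien-3-one | C=C(CCc1ccc(O[Si](C(C)C)(C(C)C)C(C)C)cc1)C(=O)CCC=C(C)C | intermediate
9 | 7-methyl-2-{2-[4-(triisopropylsilyloxy)phenyl]ethyl}-4-(trifluoroacetyl)octa-1,6-dien-3-one (racemic) | C=C(CCc1ccc(O[Si](C(C)C)(C(C)C)C(C)C)cc1)C(=O)C(CC=C(C)C)C(=O)C(F)(F)F | intermediate (not isolated)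
10 | 4-diazo-7-methyl-2-{2-[4-(triisopropylsilyloxy)phenyl]ethyl}octa-1,6-dien-3-one | C=C(CCc1ccc(O[Si](C(C)C)(C(C)C)C(C)C)cc1)C(=O)C(=[N+]=[N-])CC=C(C)C | intermediate
11 | (triisopropylsilyloxy)ethyne | C#CO[Si](C(C)C)(C(C)C)C(C)C | starting material
12 | 2-(3-methylbut-2-enyl)-3-{2-[4-(triisopropylsilyloxy)phenyl]ethyl}buta-1,3-dien-1-one | O=C=C(CC=C(C)C)C(=C)CCc1ccc(O[Si](C(C)C)(C(C)C)C(C)C)cc1 | intermediate (not isolated)
13 | 4-(3-methylbut-2-enyl)-3-(triisopropylsilyloxy)-4-{4-[4-(triisopropylsilyloxy)phenyl]but-1-en-2-yl}cyclobut-2-en-1-one (racemic) | O=C1C=C(O[Si](C(C)C)(C(C)C)C(C)C)C1(CC=C(C)C)C(=C)CCc1ccc(O[Si](C(C)C)(C(C)C)C(C)C)cc1 | intermediate (not isolated)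
14 | (3E)-4-(3-methylbut-2-enyl)-3-(triisopropylsilyloxy)-5-{2-[4-(triisopropylsilyloxy)phenyl]ethyl}hexa-1,3,5-trien-1-one | O=C=C/C(O[Si](C(C)C)(C(C)C)C(C)C)=C(/CC=C(C)C)C(=C)CCc1ccc(O[Si](C(C)C)(C(C)C)C(C)C)cc1 | intermediate (not isolated)
15 | 4-(3-methylbut-2-enyl)-3-(triisopropylsilyloxy)-5-{2-[4-(triisopropylsilyloxy)phenyl]ethyl}cyclohexa-2,4-dien-1-one | O=C1C=C(O[Si](C(C)C)(C(C)C)C(C)C)C(CC=C(C)C)=C(CCc2ccc(O[Si](C(C)C)(C(C)C)C(C)C)cc2)C1 | intermediate (not isolated)
16 | 4-(3-methylbut-2-enyl)-3-(triisopropylsilyloxy)-5-{2-[4-(triisopropylsilyloxy)phenyl]ethyl}phenol | Oc1cc(O[Si](C(C)C)(C(C)C)C(C)C)c(CC=C(C)C)c(CCc2ccc(O[Si](C(C)C)(C(C)C)C(C)C)cc2)c1 | intermediate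
17 | 1-bromo-3-methylbut-2-ene (prenyl bromide) | CC(C)=CCBr | starting material
18 | 2-(3-methylbut-2-enyl)-5-(3-methylbut-2-enyloxy)-1-(triisopropylsilyloxy)-3-{2-[4-(triisopropylsilyloxy)phenyl]ethyl}benzene | CC(C)=CCOc1cc(O[Si](C(C)C)(C(C)C)C(C)C)c(CC=C(C)C)c(CCc2ccc(O[Si](C(C)C)(C(C)C)C(C)C)cc2)c1 | intermediate
19 | 3-[2-(4-hydroxyphenyl)ethyl]-2-(3-methylbut-2-enyl)-5-(3-methylbut-2-enyloxy)phenol | CC(C)=CCOc1cc(O)c(CC=C(C)C)c(CCc2ccc(O)cc2)c1 | intermediate
20 | 4-{2-[2,2-dimethyl-7-(3-methylbut-2-enyloxy)-2H-chromen-5-yl]ethyl}phenol | CC(C)=CCOc1cc(CCc2ccc(O)cc2)c2c(c1)OC(C)(C)C=C2 | target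

## Step count and least certain steps

Total: 9 steps. Longest linear sequence: 8 steps (steps 1, 2, 4, 5, 6, 7, 8, 9); step 3 is a one-step side branch.

**Step 6 (key step).**
- What may go wrong: on loss of N2 a hydrogen of the prenyl CH2 may migrate instead of the alkenyl group, so that no ketene forms. The ketene may also be acylated away by the phenol already produced. Either process starves the cascade.
- Fallback (sets out from 17 and 11, returns at 16): the same vinylketene 12 would be generated without a carbene by thermal 4π opening of a cyclobutenone.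
  - Ethoxyethyne would be deprotonated with n-BuLi in THF/DMPU and alkylated with 17 to 1-ethoxy-5-methylhex-4-en-1-yne F1.
  - [2+2] addition of ketene to F1 would give 3-ethoxy-2-(3-methylbut-2-enyl)cyclobut-2-en-1-one F2.
  - 4-(2-Bromoethyl)phenol would be silylated as in step 1 to [4-(2-bromoethyl)phenoxy]triisopropylsilane F3 and converted with Mg in THF into {2-[4-(triisopropylsilyloxy)phenyl]ethyl}magnesium bromide F4.
  - 1,2-Addition of F4 to F2, then dilute HCl (enol ether hydrolysis and dehydration), would give 2-(3-methylbut-2-enyl)-3-{2-[4-(triisopropylsilyloxy)phenyl]ethyl}cyclobut-2-en-1-one F5.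
  - Heating F5 with 11 in toluene at 80–110 °C would pass through 12, 13, 14 and 15 to 16.

**Step 9.**
- What may go wrong: ring closure through the wrong alkene terminus (5-exo, or via an allylpalladium species formed by C–H activation), and ionisation of the aryl prenyl ether by transient zerovalent palladium.
- Fallback (sets out from 19, returns at 20): electrophilic selenocyclisation with N-(phenylselanyl)phthalimide and catalytic camphorsulfonic acid in CH2Cl2 would give, by 6-endo attack at the tertiary carbon, 4-{2-[2,2-dimethyl-7-(3-methylbut-2-enyloxy)-3-(phenylselanyl)chroman-5-yl]ethyl}phenol F6. Oxidation with NaIO4 and NaHCO3 and syn-elimination of the selenoxide toward the benzylic C4–H would give 20. The O-prenyl alkene, lacking an internal nucleophile, should only form its seleniranium ion reversibly.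

**Step 4.**
- What may go wrong: misdirected second deprotonation of the hydrazone (the minor Z isomer would lead to the internal vinyllithium), incomplete loss of N2 before the amide is added, and conjugate addition of the released amine to the enone during the quench.
- Fallback (sets out from 2 and 6, returns at 8):
  - Kinetic enolisation of 2 with KN(SiMe3)2 at −78 °C and trapping with N-phenylbis(trifluoromethanesulfonimide) would give 4-[4-(triisopropylsilyloxy)phenyl]but-1-en-2-yl trifluoromethanesulfonate F7.
  - Reduction of 6 with (i-Bu)2AlH at −78 °C would give 5-methylhex-4-enal F8.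
  - Nozaki–Hiyama–Kishi coupling of F7 and F8 (CrCl2, catalytic NiCl2, DMF) would give 7-methyl-2-{2-[4-(triisopropylsilyloxy)phenyl]ethyl}octa-1,6-dien-3-ol F9.
  - Oxidation of F9 with Dess–Martin periodinane would give 8.

**Step 7.**
- What may go wrong: C-alkylation of the ambident phenoxide at C6 or C8, or carbonate-induced loss of the ring A silyl group followed by double alkylation.
- Fallback (sets out from 16, returns at 18): Mitsunobu etherification of 16 with 3-methylbut-2-en-1-ol, PPh3 and diisopropyl azodicarboxylate in toluene at 0 °C. This activates the alcohol instead of forming a free phenoxide and makes no new compound.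

## Further compounds

F1 | step 6 | 1-ethoxy-5-methylhex-4-en-1-yne | CCOC#CCC=C(C)C
F2 | step 6 | 3-ethoxy-2-(3-methylbut-2-enyl)cyclobut-2-en-1-one | CCOC1=C(CC=C(C)C)C(=O)C1
F3 | step 6 | [4-(2-bromoethyl)phenoxy]triisopropylsilane | BrCCc1ccc(O[Si](C(C)C)(C(C)C)C(C)C)cc1
F4 | step 6 | {2-[4-(triisopropylsilyloxy)phenyl]ethyl}magnesium bromide | Br[Mg]CCc1ccc(O[Si](C(C)C)(C(C)C)C(C)C)cc1
F5 | step 6 | 2-(3-methylbut-2-enyl)-3-{2-[4-(triisopropylsilyloxy)phenyl]ethyl}cyclobut-2-en-1-one | O=C1CC(CCc2ccc(O[Si](C(C)C)(C(C)C)C(C)C)cc2)=C1CC=C(C)C
F6 | step 9 | 4-{2-[2,2-dimethyl-7-(3-methylbut-2-enyloxy)-3-(phenylselanyl)chroman-5-yl]ethyl}phenol (racemic) | CC(C)=CCOc1cc(CCc2ccc(O)cc2)c2c(c1)OC(C)(C)C([Se]c3ccccc3)C2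
F7 | step 4 | 4-[4-(triisopropylsilyloxy)phenyl]but-1-en-2-yl trifluoromethanesulfonate | C=C(CCc1ccc(O[Si](C(C)C)(C(C)C)C(C)C)cc1)OS(=O)(=O)C(F)(F)F
F8 | step 4 | 5-methylhex-4-enal | CC(C)=CCCC=O
F9 | step 4 | 7-methyl-2-{2-[4-(triisopropylsilyloxy)phenyl]ethyl}octa-1,6-dien-3-ol (racemic) | C=C(CCc1ccc(O[Si](C(C)C)(C(C)C)C(C)C)cc1)C(O)CCC=C(C)C
F0 | step 7 | none | none
A1 | alternative 1 | 1-iodo-2,4-bis(methoxymethoxy)benzene | COCOc1ccc(I)c(OCOC)c1
A2 | alternative 1 | [4-(2-bromoethyl)phenoxy]triisopropylsilane | BrCCc1ccc(O[Si](C(C)C)(C(C)C)C(C)C)cc1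
A3 | alternative 1 | 2-methylbut-3-en-2-ol | CC(C)(O)C=C
A4 | alternative 1 | (E)-4-{2,4-bis(methoxymethoxy)-6-[2-(4-triisopropylsilyloxyphenyl)ethyl]phenyl}-2-methylbut-3-en-2-ol | COCOc1cc(OCOC)c(/C=C/C(C)(C)O)c(CCc2ccc(O[Si](C(C)C)(C(C)C)C(C)C)cc2)c1
A5 | alternative 1 | 2,2-dimethyl-5-{2-[4-(triisopropylsilyloxy)phenyl]ethyl}-2H-chromen-7-ol | Oc1cc(CCc2ccc(O[Si](C(C)C)(C(C)C)C(C)C)cc2)c2C=CC(C)(C)Oc2c1
A6 | alternative 2 | 3-chloro-5-(3-methylbut-2-enyloxy)-2-(trimethylsilyl)phenyl trifluoromethanesulfonate | CC(C)=CCOc1cc(Cl)c([Si](C)(C)C)c(OS(=O)(=O)C(F)(F)F)c1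
A7 | alternative 2 | 3-methylbut-2-enal | CC(C)=CC=O
A8 | alternative 2 | 5-chloro-2,2-dimethyl-7-(3-methylbut-2-enyloxy)-2H-chromene | CC(C)=CCOc1cc(Cl)c2C=CC(C)(C)Oc2c1
A9 | alternative 3 | (E)-6-[4-(benzyloxy)phenyl]hex-3-en-2-one | CC(=O)/C=C/CCc1ccc(OCc2ccccc2)cc1
A10 | alternative 3 | dimethyl malonate | COC(=O)CC(=O)OC
A11 | alternative 3 | methyl 2-{2-[4-(benzyloxy)phenyl]ethyl}-4,6-dioxocyclohexane-1-carboxylate (racemic, enolised) | COC(=O)C1C(CCc2ccc(OCc3ccccc3)cc2)CC(=O)CC1=O
A12 | alternative 3 | methyl 2-{2-[4-(benzyloxy)phenyl]ethyl}-4,6-dihydroxybenzoate | COC(=O)c1c(O)cc(O)cc1CCc1ccc(OCc2ccccc2)cc1
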